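**Retrosynthetic overview**

1. The strategy rests on the butyrolactone ring (O1–C2(=O)–C3–C4–C5H2). C3 carries the ring C benzyl and C4 the dihydrobenzofuran-5-ylmethyl group, trans to each other. C5 is an unsubstituted OCH2 carbon, so it can be carried as a menthyl acetal stereocentre.
2. Key disconnections, made in one flask on (5R)-5-menthyloxybutenolide 6: C4–CH2(benzofuran) as the 1,4-addition of lithiated aryl dithiane 26, and C3–CH2(ring C) as benzylation of the resulting enolate by bromide 42.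
3. Dithiane 26: Evans syn-aldol (sets benzofuran C3), acid cycloetherification (closes the dihydrofuran ring, C2 trans), then Br → CHO → dithiane. Bromide 42: Evans glycolate aldol (sets C8), Mitsunobu inversion at C7 (threo → erythro), silylation, ester → CH2Br.
4. Ring order: butenolide ring from furfural (steps 1–2); dihydrofuran ring of the benzofuran (step 9); no ring closes in the key step; the lactone is re-formed by hydrolysis–reduction–relactonisation (step 25). Desilylation and hydrogenolysis finish the route.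

Key step: step 23

Remark: the benzofuran CH2OH is carried as a TBDPS ether and not as a benzyl ether, so that fluoride frees all three aliphatic hydroxyls together and the last hydrogenolysis has to cleave only the two aryl benzyl ethers.

Abbreviations used in names:
- Men = (1R,2S,5R)-2-isopropyl-5-methylcyclohexyl (l-menthyl).
- BF = aryl group of 26: (2S,3R)-2-[4-(benzyloxy)-3-methoxyphenyl]-3-{[tert-butyl(diphenyl)silyl]oxymethyl}-7-methoxy-2,3-dihydro-1-benzofuran-5-yl.
- ArC = aryl group of 42: 4-({(1R,2S)-1-[4-(benzyloxy)-3-methoxyphenyl]-1,3-bis[(tert-butyldimethylsilyl)oxy]propan-2-yl}oxy)-3-methoxyphenyl.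

**Butenolide (steps 1–2)**

Step 1
Reactants: 1 furfural
Product: 3 5-hydroxyfuran-2(5H)-one (racemic), via furan endoperoxide 2 (not isolated)
Conditions: O2, hν, methylene blue (cat.), MeOH, rt
Reagents that add atoms: oxygen, O=O
Why: Dye-sensitised photo-oxygenation, in which singlet oxygen adds [4+2] across the furan to give endoperoxide 2 and methanol attack on the formyl group lets the peroxide fragment with loss of that carbon as methyl formate.

Step 2
Reactants: 3 5-hydroxyfuran-2(5H)-one; 4 (–)-menthol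
Product: 6 (5R)-5-(Men-oxy)furan-2(5H)-one, via (5S)-epimer 5 (not isolated)
Conditions: TsOH·H2O (cat.), toluene, reflux (Dean–Stark); crystallisation from petroleum ether, mother liquor re-equilibrated with TsOH (cat.) and recrystallised
Reagents that add atoms: none
Why: Acid-catalysed acetalisation through the furanone oxocarbenium ion gives both C5 epimers, which keep interconverting under the acid while only the (5R)-epimer crystallises, so crystallisation-induced epimerisation sets C5 as R under control of the menthyl group.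

**Benzofuran dithiane (steps 3–12)**

Step 3
Reactants: 7 5-bromo-2-hydroxy-3-methoxybenzaldehyde
Product: 8 5-bromo-3-methoxy-2-(methoxymethoxy)benzaldehyde
Conditions: MOMCl, i-Pr2NEt, CH2Cl2, 0 °C → rt
Reagents that add atoms: chloromethyl methyl ether (MOMCl), COCCl
Why: Williamson-type O-alkylation of the phenol by the very reactive α-chloro ether gives a MOM acetal that withstands the basic and hydride steps ahead and leaves under the same acid that later closes the ring.

Step 4
Reactants: 8 5-bromo-3-methoxy-2-(methoxymethoxy)benzaldehyde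
Product: 9 1-[5-bromo-3-methoxy-2-(methoxymethoxy)phenyl]-2,2,2-trichloroethanol (racemic)
Conditions: CHCl3, DBU, 0 °C → rt
Reagents that add atoms: chloroform, ClC(Cl)Cl
Why: Base-mediated addition of the trichloromethyl anion to the aldehyde (Corey–Link-type carbinol formation), the new carbinol centre being racemic and destroyed in step 5.

Step 5
Reactants: 9 1-[5-bromo-3-methoxy-2-(methoxymethoxy)phenyl]-2,2,2-trichloroethanol
Product: 12 [5-bromo-3-methoxy-2-(methoxymethoxy)phenyl]acetic acid, via dichlorooxirane 10 (not isolated), via arylacetyl chloride 11 (not isolated)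
Conditions: NaBH4, NaOH, t-BuOH, 50 °C; then 1 M HCl to pH 3, 0 °C
Reagents that add atoms: sodium hydroxide, [Na+].[OH-] (one carboxyl oxygen)
Why: Jocic–Reeve-type reductive one-carbon homologation, in which hydroxide closes the carbinol to gem-dichlorooxirane 10, borohydride opens it at the benzylic carbon to acyl chloride 11 and hydroxide hydrolyses this to the arylacetate under conditions that the MOM ether and aryl bromide tolerate.

Step 6
Reactants: 12 [5-bromo-3-methoxy-2-(methoxymethoxy)phenyl]acetic acid; 13 (S)-4-benzyl-1,3-oxazolidin-2-one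
Product: 15 (4S)-4-benzyl-3-{[5-bromo-3-methoxy-2-(methoxymethoxy)phenyl]acetyl}-1,3-oxazolidin-2-one, via mixed pivalic anhydride 14 (not isolated)
Conditions: PivCl, Et3N, THF, −20 °C; then 13, LiCl, −20 °C → rt
Reagents that add atoms: none
Why: Mixed-anhydride N-acylation, in which the LiCl-activated oxazolidinone attacks the unhindered arylacetyl carbonyl of the pivalic mixed anhydride and not the hindered pivaloyl carbonyl.

Step 7
Reactants: 15 (4S)-4-benzyl-3-{[5-bromo-3-methoxy-2-(methoxymethoxy)phenyl]acetyl}-1,3-oxazolidin-2-one; 16 4-(benzyloxy)-3-methoxybenzaldehyde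
Product: 19 (4S)-4-benzyl-3-{(2S,3S)-3-[4-(benzyloxy)-3-methoxyphenyl]-2-[5-bromo-3-methoxy-2-(methoxymethoxy)phenyl]-3-hydroxypropanoyl}-1,3-oxazolidin-2-one, via boron enolate 17 (not isolated), via boron aldolate 18 (not isolated)
Conditions: Bu2BOTf, i-Pr2NEt, CH2Cl2, −78 → 0 °C; 16, −78 → 0 °C; then pH 7 buffer, MeOH, H2O2, 0 °C
Reagents that add atoms: none
Why: Evans syn-aldol reaction, in which the Z-boron enolate 17 adds to the aldehyde through a closed Zimmerman–Traxler chair on the face remote from the benzyl group of the (S)-auxiliary, setting the α-carbon (the future benzofuran C3) as 2S and the carbinol syn to it as 3S.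

Step 8
Reactants: 19 the syn-aldol imide
Product: 20 (1S,2R)-1-[4-(benzyloxy)-3-methoxyphenyl]-2-[5-bromo-3-methoxy-2-(methoxymethoxy)phenyl]propane-1,3-diol
Conditions: LiBH4, MeOH (1.5 eq), THF, 0 °C
Reagents that add atoms: none
Why: Reductive cleavage of the N-acyloxazolidinone, in which hydride attacks the more electrophilic exocyclic imide carbonyl and gives the primary alcohol with both stereocentres untouched and the auxiliary recoverable.

Step 9
Reactants: 20 (1S,2R)-1-[4-(benzyloxy)-3-methoxyphenyl]-2-[5-bromo-3-methoxy-2-(methoxymethoxy)phenyl]propane-1,3-diol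
Product: 22 {(2S,3R)-2-[4-(benzyloxy)-3-methoxyphenyl]-5-bromo-7-methoxy-2,3-dihydro-1-benzofuran-3-yl}methanol (2,3-trans), via free phenol 21 (not isolated)
Conditions: HCl (cat.), MeOH, 40 °C
Reagents that add atoms: none
Why: Acid cleaves the MOM acetal to phenol 21 and ionises the p-alkoxybenzylic alcohol to a stabilised cation that the ortho phenol captures in a 5-exo SN1 cycloetherification, C2 ending up trans to the fixed C3 substituent under thermodynamic control because the benzylic C–O bond forms reversibly under acid.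

Step 10
Reactants: 22 {(2S,3R)-2-[4-(benzyloxy)-3-methoxyphenyl]-5-bromo-7-methoxy-2,3-dihydro-1-benzofuran-3-yl}methanol
Product: 23 tert-butyl({(2S,3R)-2-[4-(benzyloxy)-3-methoxyphenyl]-5-bromo-7-methoxy-2,3-dihydro-1-benzofuran-3-yl}methoxy)diphenylsilane
Conditions: TBDPSCl, imidazole, DMF, rt
Reagents that add atoms: tert-butyl(chloro)diphenylsilane (TBDPSCl), CC(C)(C)[Si](Cl)(c1ccccc1)c1ccccc1
Why: Silylation of the unhindered primary alcohol through the N-silylimidazolium ion gives an ether that survives organolithiums and thioacetalisation and leaves with fluoride.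

Step 11
Reactants: 23 the TBDPS ether
Product: 25 (2S,3R)-2-[4-(benzyloxy)-3-methoxyphenyl]-3-{[tert-butyl(diphenyl)silyl]oxymethyl}-7-methoxy-2,3-dihydro-1-benzofuran-5-carbaldehyde, via aryllithium 24 (not isolated)
Conditions: n-BuLi, THF, −78 °C; DMF, −78 → 0 °C; then H2O
Reagents that add atoms: N,N-dimethylformamide (DMF), CN(C)C=O
Why: Bromine–lithium exchange is faster at −78 °C than any deprotonation and the aryllithium 24 is formylated by DMF through a stable hemiaminal alkoxide (Bouveault-type formylation).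

Step 12
Reactants: 25 the benzofuran-5-carbaldehyde
Product: 26 2-(BF)-1,3-dithiane
Conditions: HS(CH2)3SH, I2 (10 mol %), CH2Cl2, rt
Reagents that add atoms: propane-1,3-dithiol, SCCCS
Why: Iodine-catalysed dithioacetalisation of the aromatic aldehyde is chosen because a strong Lewis acid together with a thiol could open the acid-labile 2-aryl-dihydrobenzofuran or cleave the benzyl ether.

**Ring C bromide (steps 13–22)**

Step 13
Reactants: 27 methyl 4-hydroxy-3-methoxybenzoate (methyl vanillate); 28 bromoacetic acid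
Product: 29 [2-methoxy-4-(methoxycarbonyl)phenoxy]acetic acid
Conditions: NaH (2.2 eq), THF/DMF, 0 → 60 °C; then 1 M HCl
Reagents that add atoms: none
Why: Williamson ether synthesis in which the sodium phenoxide displaces bromide from sodium bromoacetate, whose carboxylate charge prevents side reactions at the acid.

Step 14
Reactants: 29 [2-methoxy-4-(methoxycarbonyl)phenoxy]acetic acid; 30 (R)-4-benzyl-1,3-oxazolidin-2-one
Product: 32 methyl 4-{2-[(4R)-4-benzyl-2-oxo-1,3-oxazolidin-3-yl]-2-oxoethoxy}-3-methoxybenzoate, via mixed pivalic anhydride 31 (not isolated)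
Conditions: PivCl, Et3N, THF, −20 °C; then 30, LiCl, −20 °C → rt
Reagents that add atoms: none
Why: Mixed-anhydride N-acylation as in step 6, here with the (R)-oxazolidinone attacking the unhindered aryloxyacetyl carbonyl.

Step 15
Reactants: 32 the aryloxyacetyl imide; 16 4-(benzyloxy)-3-methoxybenzaldehyde
Product: 35 methyl 4-({(1S,2R)-1-[4-(benzyloxy)-3-methoxyphenyl]-3-[(4R)-4-benzyl-2-oxo-1,3-oxazolidin-3-yl]-1-hydroxy-3-oxopropan-2-yl}oxy)-3-methoxybenzoate (syn aldol), via boron enolate 33 (not isolated), via boron aldolate 34 (not isolated)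
Conditions: Bu2BOTf, i-Pr2NEt, CH2Cl2, −78 → 0 °C; 16, −78 → 0 °C; then pH 7 buffer, MeOH, H2O2, 0 °C
Reagents that add atoms: none
Why: Evans syn-aldol reaction of the glycolate-type imide, in which the Z-boron enolate 33 reacts through a Zimmerman–Traxler chair on the face remote from the benzyl group of the (R)-auxiliary, setting the aryloxy-bearing carbon (the future C8) and, syn to it, the carbinol that step 18 inverts.

Step 16
Reactants: 35 the syn-aldol imide
Product: 36 methyl 4-({(1S,2S)-1-[4-(benzyloxy)-3-methoxyphenyl]-1,3-dihydroxypropan-2-yl}oxy)-3-methoxybenzoate (threo)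
Conditions: NaBH4, THF/H2O (4:1), 0 °C → rt
Reagents that add atoms: none
Why: Reductive removal of the auxiliary with borohydride in wet THF, conditions under which the N-acyloxazolidinone is reduced while the electron-rich aryl methyl ester is not.

Step 17
Reactants: 36 the threo diol
Product: 37 methyl 4-({(1S,2S)-1-[4-(benzyloxy)-3-methoxyphenyl]-3-[(tert-butyldimethylsilyl)oxy]-1-hydroxypropan-2-yl}oxy)-3-methoxybenzoate
Conditions: TBSCl (1.05 eq), imidazole, CH2Cl2, 0 °C
Reagents that add atoms: tert-butyl(chloro)dimethylsilane (TBSCl), CC(C)(C)[Si](C)(C)Cl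
Why: Selective silylation, since the primary alcohol reacts much faster than the hindered secondary benzylic one with one equivalent of silyl chloride at 0 °C.

Step 18
Reactants: 37 the threo mono-silyl ether
Product: 38 (1R,2S)-1-[4-(benzyloxy)-3-methoxyphenyl]-3-[(tert-butyldimethylsilyl)oxy]-2-[2-methoxy-4-(methoxycarbonyl)phenoxy]propyl 4-nitrobenzoate
Conditions: 4-nitrobenzoic acid, PPh3, DIAD, toluene, 0 °C → rt
Reagents that add atoms: 4-nitrobenzoic acid, OC(=O)c1ccc(cc1)[N+](=O)[O-]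
Why: Mitsunobu reaction, in which the alkoxyphosphonium ion of the benzylic alcohol is displaced by 4-nitrobenzoate in an SN2 step with inversion, turning threo (1S,2S) into erythro (1R,2S), with the electron-withdrawing neighbouring aryloxy group and the non-polar solvent disfavouring ionisation.

Step 19
Reactants: 38 the erythro 4-nitrobenzoate
Product: 39 methyl 4-({(1R,2S)-1-[4-(benzyloxy)-3-methoxyphenyl]-3-[(tert-butyldimethylsilyl)oxy]-1-hydroxypropan-2-yl}oxy)-3-methoxybenzoate (erythro)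
Conditions: K2CO3 (0.2 eq), MeOH, 0 °C → rt
Reagents that add atoms: none
Why: Base-catalysed transesterification removes the activated 4-nitrobenzoate, while the aryl methyl ester merely exchanges with methanol and the primary silyl ether is stable.

Step 20
Reactants: 39 the erythro alcohol
Product: 40 methyl 4-({(1R,2S)-1-[4-(benzyloxy)-3-methoxyphenyl]-1,3-bis[(tert-butyldimethylsilyl)oxy]propan-2-yl}oxy)-3-methoxybenzoate
Conditions: TBSOTf, 2,6-lutidine, CH2Cl2, −78 → 0 °C
Reagents that add atoms: tert-butyldimethylsilyl triflate (TBSOTf), CC(C)(C)[Si](C)(C)OS(=O)(=O)C(F)(F)F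
Why: Silylation of the hindered secondary alcohol with the silyl triflate and a non-nucleophilic base at low temperature, which avoids ionising the benzylic position.

Step 21
Reactants: 40 the bis-silyl ether ester
Product: 41 (ArC)methanol
Conditions: i-Bu2AlH (2.5 eq), CH2Cl2, −78 → 0 °C; then KNaC4H4O6 (aq.)
Reagents that add atoms: none
Why: Hydride reduction of the aryl ester to the benzylic alcohol through the aldehyde, with silyl and benzyl ethers inert to the aluminium hydride.

Step 22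
Reactants: 41 (ArC)methanol
Product: 42 (ArC)methyl bromide
Conditions: CBr4, PPh3, CH2Cl2, 0 °C; used at once
Reagents that add atoms: carbon tetrabromide, BrC(Br)(Br)Br
Why: Appel reaction, in which the alkoxyphosphonium ion of the primary benzylic alcohol is displaced by bromide under neutral conditions that leave the silyl ethers intact.

**Key step and endgame (steps 23–27)**

Step 23
Reactants: 26 2-(BF)-1,3-dithiane; 6 (5R)-5-(Men-oxy)furan-2(5H)-one; 42 (ArC)methyl bromide
Product: 45 (3R,4R,5R)-3-[(ArC)methyl]-4-[2-(BF)-1,3-dithian-2-yl]-5-(Men-oxy)oxolan-2-one, via lithiated dithiane 43 (not isolated), via lithium enolate 44 (not isolated)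
Conditions: n-BuLi, THF, −78 → −30 °C; 6, −78 °C; 42, DMPU, −78 °C → rt
Reagents that add atoms: none
Why: n-BuLi removes the dithiane C2–H, the most acidic C–H because two sulfurs and the arene flank it, to give the soft tertiary carbanion 43, which adds 1,4 to the butenolide; the lithium lactone enolate 44 is then C-benzylated by the reactive p-alkoxybenzylic bromide in an SN2 step. The closest known reaction type is the tandem conjugate addition of lithiated aryl dithianes to 5-alkoxyfuran-2(5H)-ones with benzylic halide trapping, as used for trans-dibenzylbutyrolactone lignans. No ring is closed: the two C–C bonds C4–C(dithiane) and C3–CH2Ar form on the existing five-membered ring. C4 is controlled by the C5 menthyloxy group, which shields one face of the planar butenolide so that the nucleophile enters anti to it (4,5-trans), and C3 is controlled by the new bulky dithianyl group at C4, which sends the bromide to the opposite enolate face (3,4-trans), giving (3R,4R,5R). The step needs 1,4- over 1,2-addition, which the delocalised sulfur-stabilised anion secures, and C-monoalkylation, which the lithium enolate, the benzylic electrophile and the crowded neighbouring carbon secure; the four stereocentres already present in 26 and 42 carry no acidic hydrogen under these conditions and are not touched.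

Step 24
Reactants: 45 the dithiane lactone acetal
Product: 46 (3R,4R,5R)-3-[(ArC)methyl]-4-[(BF)methyl]-5-(Men-oxy)oxolan-2-one
Conditions: NiCl2·6H2O, NaBH4, MeOH/THF, 0 °C
Reagents that add atoms: none
Why: Reductive desulfurisation with nickel boride formed in the flask, which hydrogenolyses both benzylic C–S bonds while benzyl ethers, silyl ethers and the lactone acetal are not attacked under these mild conditions.

Step 25
Reactants: 46 the desulfurised lactone acetal
Product: 49 (3R,4R)-3-[(ArC)methyl]-4-[(BF)methyl]oxolan-2-one, via formyl carboxylate 47 (not isolated), via hydroxy carboxylate 48 (not isolated)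
Conditions: NaBH4, KOH, THF/MeOH/H2O, 0 °C → rt; then KHSO4 (aq.) to pH 3, rt
Reagents that add atoms: potassium hydroxide, [K+].[OH-] (its oxygen enters the carboxyl group and can remain as the lactone carbonyl oxygen)
Why: Hydrolysis–reduction–relactonisation of the pseudo-ester, in which hydroxide opens the lactone, the menthyl hemiacetal collapses to aldehyde 47, borohydride reduces it at once to alcohol 48 and acidification closes the γ-hydroxy acid, so the former acetal carbon becomes the lactone OCH2 while the carbonyl stays next to the carbon bearing the ring C benzyl and the trans C3/C4 pair, also the thermodynamically preferred one, is kept.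

Step 26
Reactants: 49 the silyl-protected lactone
Product: 50 (3R,4R)-3-(4-{[(1R,2S)-1-[4-(benzyloxy)-3-methoxyphenyl]-1,3-dihydroxypropan-2-yl]oxy}-3-methoxybenzyl)-4-({(2S,3R)-2-[4-(benzyloxy)-3-methoxyphenyl]-3-(hydroxymethyl)-7-methoxy-2,3-dihydro-1-benzofuran-5-yl}methyl)oxolan-2-one
Conditions: TBAF (4 eq), AcOH (4 eq), THF, 0 °C → rt
Reagents that add atoms: none
Why: Fluoride-mediated desilylation, driven by Si–F bond formation, removes all three silyl ethers and is buffered with acetic acid so that the lactone is not exposed to strong base while the phenols are still benzylated.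

Step 27
Reactants: 50 the bis(benzyl ether) triol
Product: 51 CNP0298853.1, (3R,4R)-3-(4-{[(1R,2S)-1,3-dihydroxy-1-(4-hydroxy-3-methoxyphenyl)propan-2-yl]oxy}-3-methoxybenzyl)-4-{[(2S,3R)-2-(4-hydroxy-3-methoxyphenyl)-3-(hydroxymethyl)-7-methoxy-2,3-dihydro-1-benzofuran-5-yl]methyl}oxolan-2-one
Conditions: H2 (1 atm), 10% Pd/C, EtOAc/EtOH, rt
Reagents that add atoms: none
Why: Catalytic hydrogenolysis of the two aryl benzyl ethers, which under neutral conditions at 1 atm should cleave much faster than the secondary benzylic alcohol or the cyclic benzylic aryl ether of the dihydrobenzofuran.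

**Compound list**

1 | furfural | O=Cc1ccco1 | starting material
2 | 1-formyl-2,3,7-trioxabicyclo[2.2.1]hept-5-ene (furan endoperoxide, racemic) | O=CC12C=CC(OO1)O2 | intermediate
3 | 5-hydroxyfuran-2(5H)-one (racemic) | OC1OC(=O)C=C1 | intermediate
4 | (–)-menthol, (1R,2S,5R)-2-isopropyl-5-methylcyclohexan-1-ol | C[C@@H]1CC[C@H]([C@@H](C1)O)C(C)C | starting material
5 | (5S)-5-(Men-oxy)furan-2(5H)-one | O=C1C=C[C@@H](O[C@@H]2C[C@H](C)CC[C@H]2C(C)C)O1 | intermediate
6 | (5R)-5-(Men-oxy)furan-2(5H)-one | O=C1C=C[C@H](O[C@@H]2C[C@H](C)CC[C@H]2C(C)C)O1 | intermediate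
7 | 5-bromo-2-hydroxy-3-methoxybenzaldehyde | COc1cc(Br)cc(C=O)c1O | starting material
8 | 5-bromo-3-methoxy-2-(methoxymethoxy)benzaldehyde | COCOc1c(OC)cc(Br)cc1C=O | intermediate
9 | 1-[5-bromo-3-methoxy-2-(methoxymethoxy)phenyl]-2,2,2-trichloroethanol (racemic) | COCOc1c(OC)cc(Br)cc1C(O)C(Cl)(Cl)Cl | intermediate
10 | 3-[5-bromo-3-methoxy-2-(methoxymethoxy)phenyl]-2,2-dichlorooxirane (racemic) | COCOc1c(OC)cc(Br)cc1C1OC1(Cl)Cl | intermediate
11 | [5-bromo-3-methoxy-2-(methoxymethoxy)phenyl]acetyl chloride | COCOc1c(OC)cc(Br)cc1CC(=O)Cl | intermediate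
12 | [5-bromo-3-methoxy-2-(methoxymethoxy)phenyl]acetic acid | COCOc1c(OC)cc(Br)cc1CC(=O)O | intermediate
13 | (S)-4-benzyl-1,3-oxazolidin-2-one | O=C1N[C@@H](Cc2ccccc2)CO1 | starting material
14 | mixed anhydride of 12 with pivalic acid | COCOc1c(OC)cc(Br)cc1CC(=O)OC(=O)C(C)(C)C | intermediate
15 | (4S)-4-benzyl-3-{[5-bromo-3-methoxy-2-(methoxymethoxy)phenyl]acetyl}-1,3-oxazolidin-2-one | COCOc1c(OC)cc(Br)cc1CC(=O)N1[C@@H](Cc2ccccc2)COC1=O | intermediate
16 | 4-(benzyloxy)-3-methoxybenzaldehyde (O-benzylvanillin) | COc1cc(C=O)ccc1OCc1ccccc1 | starting material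
17 | Z-dibutylboron enolate of 15 | CCCCB(CCCC)O/C(=C\c1cc(Br)cc(OC)c1OCOC)N1[C@@H](Cc2ccccc2)COC1=O | intermediate
18 | O-dibutylboron aldolate of 19 | COCOc1c(OC)cc(Br)cc1[C@H](C(=O)N1[C@@H](Cc2ccccc2)COC1=O)[C@H](OB(CCCC)CCCC)c1ccc(OCc2ccccc2)c(OC)c1 | intermediate
19 | (4S)-4-benzyl-3-{(2S,3S)-3-[4-(benzyloxy)-3-methoxyphenyl]-2-[5-bromo-3-methoxy-2-(methoxymethoxy)phenyl]-3-hydroxypropanoyl}-1,3-oxazolidin-2-one | COCOc1c(OC)cc(Br)cc1[C@H](C(=O)N1[C@@H](Cc2ccccc2)COC1=O)[C@H](O)c1ccc(OCc2ccccc2)c(OC)c1 | intermediate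
20 | (1S,2R)-1-[4-(benzyloxy)-3-methoxyphenyl]-2-[5-bromo-3-methoxy-2-(methoxymethoxy)phenyl]propane-1,3-diol | COCOc1c(OC)cc(Br)cc1[C@H](CO)[C@H](O)c1ccc(OCc2ccccc2)c(OC)c1 | intermediate
21 | (1S,2R)-1-[4-(benzyloxy)-3-methoxyphenyl]-2-(5-bromo-2-hydroxy-3-methoxyphenyl)propane-1,3-diol | COc1cc(Br)cc([C@H](CO)[C@H](O)c2ccc(OCc3ccccc3)c(OC)c2)c1O | intermediate
22 | {(2S,3R)-2-[4-(benzyloxy)-3-methoxyphenyl]-5-bromo-7-methoxy-2,3-dihydro-1-benzofuran-3-yl}methanol | Brc1cc(OC)c2c(c1)[C@H](CO)[C@@H](c1ccc(OCc3ccccc3)c(OC)c1)O2 | intermediate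
23 | tert-butyl({(2S,3R)-2-[4-(benzyloxy)-3-methoxyphenyl]-5-bromo-7-methoxy-2,3-dihydro-1-benzofuran-3-yl}methoxy)diphenylsilane | Brc1cc(OC)c2c(c1)[C@H](CO[Si](c1ccccc1)(c1ccccc1)C(C)(C)C)[C@@H](c1ccc(OCc3ccccc3)c(OC)c1)O2 | intermediate
24 | (BF)lithium | [Li]c1cc(OC)c2c(c1)[C@H](CO[Si](c1ccccc1)(c1ccccc1)C(C)(C)C)[C@@H](c1ccc(OCc3ccccc3)c(OC)c1)O2 | intermediate
25 | (2S,3R)-2-[4-(benzyloxy)-3-methoxyphenyl]-3-{[tert-butyl(diphenyl)silyl]oxymethyl}-7-methoxy-2,3-dihydro-1-benzofuran-5-carbaldehyde | O=Cc1cc(OC)c2c(c1)[C@H](CO[Si](c1ccccc1)(c1ccccc1)C(C)(C)C)[C@@H](c1ccc(OCc3ccccc3)c(OC)c1)O2 | intermediate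
26 | 2-(BF)-1,3-dithiane | S1CCCSC1c1cc(OC)c2c(c1)[C@H](CO[Si](c1ccccc1)(c1ccccc1)C(C)(C)C)[C@@H](c1ccc(OCc3ccccc3)c(OC)c1)O2 | intermediate
27 | methyl 4-hydroxy-3-methoxybenzoate (methyl vanillate) | COC(=O)c1ccc(O)c(OC)c1 | starting material
28 | bromoacetic acid | OC(=O)CBr | starting material
29 | [2-methoxy-4-(methoxycarbonyl)phenoxy]acetic acid | COC(=O)c1ccc(OCC(=O)O)c(OC)c1 | intermediate
30 | (R)-4-benzyl-1,3-oxazolidin-2-one | O=C1N[C@H](Cc2ccccc2)CO1 | starting material
31 | mixed anhydride of 29 with pivalic acid | COC(=O)c1ccc(OCC(=O)OC(=O)C(C)(C)C)c(OC)c1 | intermediate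
32 | methyl 4-{2-[(4R)-4-benzyl-2-oxo-1,3-oxazolidin-3-yl]-2-oxoethoxy}-3-methoxybenzoate | COC(=O)c1ccc(OCC(=O)N2[C@H](Cc3ccccc3)COC2=O)c(OC)c1 | intermediate
33 | Z-dibutylboron enolate of 32 | CCCCB(CCCC)O/C(=C\Oc1ccc(C(=O)OC)cc1OC)N1[C@H](Cc2ccccc2)COC1=O | intermediate
34 | O-dibutylboron aldolate of 35 | COc1cc([C@H](OB(CCCC)CCCC)[C@H](C(=O)N2[C@H](Cc3ccccc3)COC2=O)Oc2ccc(C(=O)OC)cc2OC)ccc1OCc1ccccc1 | intermediate
35 | methyl 4-({(1S,2R)-1-[4-(benzyloxy)-3-methoxyphenyl]-3-[(4R)-4-benzyl-2-oxo-1,3-oxazolidin-3-yl]-1-hydroxy-3-oxopropan-2-yl}oxy)-3-methoxybenzoate | COc1cc([C@H](O)[C@H](C(=O)N2[C@H](Cc3ccccc3)COC2=O)Oc2ccc(C(=O)OC)cc2OC)ccc1OCc1ccccc1 | intermediate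
36 | methyl 4-({(1S,2S)-1-[4-(benzyloxy)-3-methoxyphenyl]-1,3-dihydroxypropan-2-yl}oxy)-3-methoxybenzoate (threo) | COc1cc([C@H](O)[C@H](CO)Oc2ccc(C(=O)OC)cc2OC)ccc1OCc1ccccc1 | intermediate
37 | methyl 4-({(1S,2S)-1-[4-(benzyloxy)-3-methoxyphenyl]-3-[(tert-butyldimethylsilyl)oxy]-1-hydroxypropan-2-yl}oxy)-3-methoxybenzoate | COc1cc([C@H](O)[C@H](CO[Si](C)(C)C(C)(C)C)Oc2ccc(C(=O)OC)cc2OC)ccc1OCc1ccccc1 | intermediate
38 | (1R,2S)-1-[4-(benzyloxy)-3-methoxyphenyl]-3-[(tert-butyldimethylsilyl)oxy]-2-[2-methoxy-4-(methoxycarbonyl)phenoxy]propyl 4-nitrobenzoate | COc1cc([C@@H](OC(=O)c2ccc(cc2)[N+](=O)[O-])[C@H](CO[Si](C)(C)C(C)(C)C)Oc2ccc(C(=O)OC)cc2OC)ccc1OCc1ccccc1 | intermediate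
39 | methyl 4-({(1R,2S)-1-[4-(benzyloxy)-3-methoxyphenyl]-3-[(tert-butyldimethylsilyl)oxy]-1-hydroxypropan-2-yl}oxy)-3-methoxybenzoate (erythro) | COc1cc([C@@H](O)[C@H](CO[Si](C)(C)C(C)(C)C)Oc2ccc(C(=O)OC)cc2OC)ccc1OCc1ccccc1 | intermediate
40 | methyl 4-({(1R,2S)-1-[4-(benzyloxy)-3-methoxyphenyl]-1,3-bis[(tert-butyldimethylsilyl)oxy]propan-2-yl}oxy)-3-methoxybenzoate | COc1cc([C@@H](O[Si](C)(C)C(C)(C)C)[C@H](CO[Si](C)(C)C(C)(C)C)Oc2ccc(C(=O)OC)cc2OC)ccc1OCc1ccccc1 | intermediate
41 | (ArC)methanol | COc1cc([C@@H](O[Si](C)(C)C(C)(C)C)[C@H](CO[Si](C)(C)C(C)(C)C)Oc2ccc(CO)cc2OC)ccc1OCc1ccccc1 | intermediate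
42 | (ArC)methyl bromide | COc1cc([C@@H](O[Si](C)(C)C(C)(C)C)[C@H](CO[Si](C)(C)C(C)(C)C)Oc2ccc(CBr)cc2OC)ccc1OCc1ccccc1 | intermediate
43 | 2-lithio-2-(BF)-1,3-dithiane | [Li]C1(SCCCS1)c1cc(OC)c2c(c1)[C@H](CO[Si](c1ccccc1)(c1ccccc1)C(C)(C)C)[C@@H](c1ccc(OCc3ccccc3)c(OC)c1)O2 | intermediate
44 | lithium enolate of (4R,5R)-4-[2-(BF)-1,3-dithian-2-yl]-5-(Men-oxy)oxolan-2-one | [Li]OC1=C[C@@H](C2(SCCCS2)c2cc(OC)c3c(c2)[C@H](CO[Si](c2ccccc2)(c2ccccc2)C(C)(C)C)[C@@H](c2ccc(OCc4ccccc4)c(OC)c2)O3)[C@H](O[C@@H]2C[C@H](C)CC[C@H]2C(C)C)O1 | intermediate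
45 | (3R,4R,5R)-3-[(ArC)methyl]-4-[2-(BF)-1,3-dithian-2-yl]-5-(Men-oxy)oxolan-2-one | COc1cc([C@@H](O[Si](C)(C)C(C)(C)C)[C@H](CO[Si](C)(C)C(C)(C)C)Oc2ccc(C[C@H]3C(=O)O[C@@H](O[C@@H]6C[C@H](C)CC[C@H]6C(C)C)[C@@H]3C3(SCCCS3)c3cc(OC)c4c(c3)[C@H](CO[Si](c3ccccc3)(c3ccccc3)C(C)(C)C)[C@@H](c3ccc(OCc5ccccc5)c(OC)c3)O4)cc2OC)ccc1OCc1ccccc1 | intermediate
46 | (3R,4R,5R)-3-[(ArC)methyl]-4-[(BF)methyl]-5-(Men-oxy)oxolan-2-one | COc1cc([C@@H](O[Si](C)(C)C(C)(C)C)[C@H](CO[Si](C)(C)C(C)(C)C)Oc2ccc(C[C@H]3C(=O)O[C@@H](O[C@@H]6C[C@H](C)CC[C@H]6C(C)C)[C@@H]3Cc3cc(OC)c4c(c3)[C@H](CO[Si](c3ccccc3)(c3ccccc3)C(C)(C)C)[C@@H](c3ccc(OCc5ccccc5)c(OC)c3)O4)cc2OC)ccc1OCc1ccccc1 | intermediate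
47 | potassium (2R,3R)-2-[(ArC)methyl]-3-[(BF)methyl]-4-oxobutanoate | COc1cc([C@@H](O[Si](C)(C)C(C)(C)C)[C@H](CO[Si](C)(C)C(C)(C)C)Oc2ccc(C[C@@H](C(=O)[O-])[C@H](C=O)Cc3cc(OC)c4c(c3)[C@H](CO[Si](c3ccccc3)(c3ccccc3)C(C)(C)C)[C@@H](c3ccc(OCc5ccccc5)c(OC)c3)O4)cc2OC)ccc1OCc1ccccc1.[K+] | intermediate
48 | potassium (2R,3R)-2-[(ArC)methyl]-3-[(BF)methyl]-4-hydroxybutanoate | COc1cc([C@@H](O[Si](C)(C)C(C)(C)C)[C@H](CO[Si](C)(C)C(C)(C)C)Oc2ccc(C[C@@H](C(=O)[O-])[C@H](CO)Cc3cc(OC)c4c(c3)[C@H](CO[Si](c3ccccc3)(c3ccccc3)C(C)(C)C)[C@@H](c3ccc(OCc5ccccc5)c(OC)c3)O4)cc2OC)ccc1OCc1ccccc1.[K+] | intermediate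
49 | (3R,4R)-3-[(ArC)methyl]-4-[(BF)methyl]oxolan-2-one | COc1cc([C@@H](O[Si](C)(C)C(C)(C)C)[C@H](CO[Si](C)(C)C(C)(C)C)Oc2ccc(C[C@H]3C(=O)OC[C@@H]3Cc3cc(OC)c4c(c3)[C@H](CO[Si](c3ccccc3)(c3ccccc3)C(C)(C)C)[C@@H](c3ccc(OCc5ccccc5)c(OC)c3)O4)cc2OC)ccc1OCc1ccccc1 | intermediate
50 | (3R,4R)-3-(4-{[(1R,2S)-1-[4-(benzyloxy)-3-methoxyphenyl]-1,3-dihydroxypropan-2-yl]oxy}-3-methoxybenzyl)-4-({(2S,3R)-2-[4-(benzyloxy)-3-methoxyphenyl]-3-(hydroxymethyl)-7-methoxy-2,3-dihydro-1-benzofuran-5-yl}methyl)oxolan-2-one | COc1cc([C@@H](O)[C@H](CO)Oc2ccc(C[C@H]3C(=O)OC[C@@H]3Cc3cc(OC)c4c(c3)[C@H](CO)[C@@H](c3ccc(OCc5ccccc5)c(OC)c3)O4)cc2OC)ccc1OCc1ccccc1 | intermediate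
51 | CNP0298853.1 | COc1cc([C@@H](O)[C@H](CO)Oc2ccc(C[C@H]3C(=O)OC[C@@H]3Cc3cc(OC)c4c(c3)[C@H](CO)[C@@H](c3ccc(O)c(OC)c3)O4)cc2OC)ccc1O | target

**Step count and risks**

Total step count: 27 (steps 1–2 butenolide, 3–12 dithiane, 13–22 bromide, 23 key step, 24–27 endgame).
Longest linear sequence: 15 steps (steps 3–12, then 23–27, from 7); the branch through steps 13–22 is equally long.

Steps most likely to fail:

Step 23 (tandem addition–alkylation). The enolate 44 sits next to the fully substituted dithiane carbon, so C-benzylation may be slower than proton transfer to the enolate or decomposition of the labile electron-rich bromide. Fallback, two separate C–C bond formations instead of one tandem event: setting out from 26 and 6, the lithiated dithiane is added as before and the enolate is protonated with water to give the isolable 4,5-trans conjugate adduct (4R,5R)-4-[2-(BF)-1,3-dithian-2-yl]-5-(Men-oxy)oxolan-2-one F1. Its enolate is then regenerated with LiN(SiMe3)2 in THF/DMPU at −78 °C and alkylated with 42 anti to the C4 substituent, which comes back to the route at 45.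

Step 18 (Mitsunobu inversion). Ionisation of the p-alkoxybenzylic alkoxyphosphonium ion, with loss of stereospecificity, or elimination to the enol ether may compete with the SN2 displacement. Fallback, redox inversion instead of substitution: setting out from 37, oxidation with Dess–Martin periodinane (NaHCO3, CH2Cl2, 0 °C) gives the α-aryloxy ketone methyl 4-({(2S)-1-[4-(benzyloxy)-3-methoxyphenyl]-3-[(tert-butyldimethylsilyl)oxy]-1-oxopropan-2-yl}oxy)-3-methoxybenzoate F2. Reduction with Zn(BH4)2 in Et2O at −20 °C delivers hydride to the zinc chelate of the carbonyl and aryloxy oxygens on the face anti to the CH2OTBS group, which should give the erythro alcohol; this comes back to the route at 39, and step 19 is skipped.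

Step 9 (acid cycloetherification). The benzylic cation of the free 1,3-diol may fragment with loss of formaldehyde, or lose a proton to a stilbene, before the phenol captures it. Fallback, ring closure before removal of the auxiliary: setting out from 19, TFA in CH2Cl2 at 0 °C cleaves the MOM ether and ionises the carbinol while the future CH2OH carbon is still the imide carbonyl, so no hydroxymethyl group is present to fragment. This gives the 2,3-trans imide (4S)-4-benzyl-3-({(2S,3S)-2-[4-(benzyloxy)-3-methoxyphenyl]-5-bromo-7-methoxy-2,3-dihydro-1-benzofuran-3-yl}carbonyl)-1,3-oxazolidin-2-one F3; LiBH4 (THF, MeOH, 0 °C) then removes the auxiliary and comes back to the route at 22.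

**Further compounds**

F1 | step 23 | (4R,5R)-4-[2-(BF)-1,3-dithian-2-yl]-5-(Men-oxy)oxolan-2-one | O=C1C[C@@H](C2(SCCCS2)c2cc(OC)c3c(c2)[C@H](CO[Si](c2ccccc2)(c2ccccc2)C(C)(C)C)[C@@H](c2ccc(OCc4ccccc4)c(OC)c2)O3)[C@H](O[C@@H]2C[C@H](C)CC[C@H]2C(C)C)O1
F2 | step 18 | methyl 4-({(2S)-1-[4-(benzyloxy)-3-methoxyphenyl]-3-[(tert-butyldimethylsilyl)oxy]-1-oxopropan-2-yl}oxy)-3-methoxybenzoate | COc1cc(C(=O)[C@H](CO[Si](C)(C)C(C)(C)C)Oc2ccc(C(=O)OC)cc2OC)ccc1OCc1ccccc1
F3 | step 9 | (4S)-4-benzyl-3-({(2S,3S)-2-[4-(benzyloxy)-3-methoxyphenyl]-5-bromo-7-methoxy-2,3-dihydro-1-benzofuran-3-yl}carbonyl)-1,3-oxazolidin-2-one | Brc1cc(OC)c2c(c1)[C@H](C(=O)N1[C@@H](Cc3ccccc3)COC1=O)[C@@H](c1ccc(OCc3ccccc3)c(OC)c1)O2
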